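Plan
- Retrosynthesis cuts C2–C3 and C4a–C8a of the chromenone. The ring oxygen O1 with its two neighbours C2 and C8a is read as the 2,5-positions of a furan, and C3–C4(O)–C4a as a 2-oxyallyl cation whose trigger is an epoxide on C4a–C5.
- The remaining cuts are chain bonds: C1'–C2' of the heptadecyl group (Wittig) and the enone C=C of the acyclic precursor (cross-metathesis).
- Forward: furan is alkylated, extended to an E-enone, epoxidised and enol-silylated. One intramolecular (4+3) cycloaddition then closes the carbocycle (C4a–C8a) and the pyranone ring (C2–C3) together, leaving a temporary CH=CH bridge between C2 and C8a.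
- The bridge is ozonolysed: its carbon on C2 becomes C1' of the side chain, its carbon on C8a leaves as CO2 while C4a=C8a forms, and C5 is oxidised to the ketone.
- Stereochemistry: catalytic asymmetric epoxidation sets C5, which relays to C2 in the cycloaddition and is then erased. The C4 hydroxyl comes from hydride attack on the bicyclic ketone anti to the bridge, cis to the C2 chain.

Key step: step 5

Assumption: the lanthanum–(R)-BINOL catalyst is taken to give the (3S,4R)-epoxide, and the cycloaddition to proceed with inversion at the epoxide carbon with the tether carbon syn to the silyloxy group; if either sense is the opposite, (S)-BINOL is used in step 3.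

Chromane numbering (O1, C2, C3, C4, C4a, C5–C8, C8a) is used for all bicyclic and tricyclic compounds.

Step 1
Reactants: 1 furan; 2 5-bromopent-1-ene
Product: 4 2-(pent-4-en-1-yl)furan, via 2-furyllithium 3 (not isolated)
Conditions: n-BuLi, THF, 0 °C; then 2, 0 °C to rt
Reagents that add atoms: none
Why: α-Lithiation of furan and SN2 alkylation with a primary bromide should give the 2-alkylfuran; no stereocentre is formed.

Step 2
Reactants: 4 2-(pent-4-en-1-yl)furan; 5 but-3-en-2-one
Product: 6 (3E)-7-(furan-2-yl)hept-3-en-2-one
Conditions: second-generation Grubbs catalyst RuCl2(=CHPh)(H2IMes)(PCy3) (3 mol%), 5 (3 equiv), CH2Cl2, 40 °C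
Reagents that add atoms: none
Why: Olefin cross-metathesis of a terminal alkene with an electron-poor enone partner should give the E-enone selectively, the furan being inert to the ruthenium carbene.

Step 3
Reactants: 6 (3E)-7-(furan-2-yl)hept-3-en-2-one
Product: 7 1-{(2S,3R)-3-[3-(furan-2-yl)propyl]oxiran-2-yl}ethan-1-one (trans-epoxy ketone)
Conditions: La(O-i-Pr)3, (R)-BINOL, Ph3As=O (5 mol% each), t-BuOOH, 4 Å molecular sieves, THF, rt
Reagents that add atoms: tert-butyl hydroperoxide, CC(C)(C)OO
Why: Nucleophilic asymmetric epoxidation of an (E)-alkyl enone by the lanthanum–BINOL–arsine oxide peroxide (Shibasaki epoxidation) should set both epoxide carbons from the catalyst, the trans geometry following from the E-alkene.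

Step 4
Reactants: 7 trans-epoxy ketone
Product: 8 triethyl[(1-{(2S,3R)-3-[3-(furan-2-yl)propyl]oxiran-2-yl}ethenyl)oxy]silane
Conditions: Et3SiOTf, Et3N (excess), CH2Cl2, −78 °C
Reagents that add atoms: triethylsilyl trifluoromethanesulfonate, CC[Si](CC)(CC)OS(=O)(=O)C(F)(F)F
Why: Soft enolisation and O-silylation on the methyl side should give the 2-silyloxy-1-alkene (silyl enol ether formation), the excess amine keeping the triflate from activating the epoxide.

Step 5
Reactants: 8 epoxy enol silane
Product: 9 (2R,4aS,5R,8aR)-5-(triethylsilyloxy)-4a,5,6,7,8,8a-hexahydro-2H-2,8a-ethenochromen-4(3H)-one (an 8-oxabicyclo[3.2.1]oct-6-en-3-one fused to a cyclohexane; the CH=CH bridge joins C2 and C8a)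
Conditions: Et3SiOTf (0.1 equiv), CH2Cl2, −78 °C; Et3N quench
Reagents that add atoms: none
Why: Silylation of the epoxide oxygen triggers attack of the tether-bearing furan α-carbon on the epoxide carbon next to the enol silane with inversion, the enol silane acting as an incipient 2-silyloxyallyl cation whose CH2 terminus then bonds to the other furan α-carbon, and loss of the silyl cation from the carbonyl oxygen turns the catalyst over. The closest known reaction type is the intramolecular (4+3) cycloaddition of epoxy enol silanes, as oxyallyl cation equivalents, with tethered furans. The cyclohexane ring closes by 6-endo opening of the epoxide by the furan carbon (C4a–C8a), and the seven-membered ring, whose oxygen-bridged half is the future pyran ring, closes by the second bond C2–C3 on the same furan face, a (4+3) cycloaddition suprafacial on both partners. C5 keeps the epoxide configuration, C4a is set by inversion, and C8a and C2 are set by the furan face that the three-carbon tether presents when the forming ring adopts a chair with the silyloxy group equatorial and the tether carbon syn to the enol oxygen. The step needs ipso attack at the substituted furan carbon instead of Friedel–Crafts alkylation at the furan β-carbon or rearrangement of the epoxide; the short tether, the allylic stabilisation that directs opening to the carbon next to the enol silane, and the low temperature should secure this.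

Step 6
Reactants: 9 tricyclic ketone
Product: 11 (2R,4R,4aS,5R,8aR)-5-(triethylsilyloxy)-3,4,4a,5,6,7,8,8a-octahydro-2H-2,8a-ethenochromen-4-yl acetate (acetoxy on the face of the CH=CH bridge), via lithium alkoxide 10 (not isolated)
Conditions: LiBH(s-Bu)3, THF, −78 °C; then Ac2O, DMAP, −78 °C to rt
Reagents that add atoms: acetic anhydride, CC(=O)OC(C)=O
Why: The bulky hydride should add from the open face of the bicyclic ketone anti to the CH=CH bridge (substrate-controlled reduction), which puts the C4 oxygen on the bridge face, cis to the carbon that becomes the C2 chain, and the alkoxide is trapped as the acetate.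

Step 7
Reactants: 11 acetate
Product: 13 (2R,4R,4aS,5R,8aS)-2,8a-diformyl-5-(triethylsilyloxy)octahydro-2H-chromen-4-yl acetate, via secondary ozonide 12 (not isolated)
Conditions: O3, CH2Cl2, −78 °C; then PPh3, −78 °C to rt
Reagents that add atoms: ozone, [O-][O+]=O
Why: Ozonolysis with reductive work-up cleaves only the strained C=C bond and so unzips the temporary bridge to the cis-2,8a-diformyl tetrahydropyran without touching a stereocentre.

Step 8
Reactants: 13 dialdehyde; 14 hexadecyltriphenylphosphonium bromide
Product: 16 (2R,4R,4aS,5R,8aS)-8a-formyl-2-[(1Z)-heptadec-1-en-1-yl]-5-(triethylsilyloxy)octahydro-2H-chromen-4-yl acetate, via hexadecylidenetriphenylphosphorane 15 (not isolated)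
Conditions: 14, NaN(SiMe3)2, THF, 0 °C; then 13 (1.0 equiv of ylide), −78 °C
Reagents that add atoms: none
Why: In this Wittig olefination the non-stabilised ylide should react much faster with the unhindered formyl group on the tertiary C2 than with the neopentyl-type formyl group on the quaternary C8a, and the low temperature guards the C2 stereocentre against enolisation.

Step 9
Reactants: 16 Z-alkene aldehyde
Product: 17 (2S,4R,4aS,5R,8aS)-8a-formyl-2-heptadecyl-5-(triethylsilyloxy)octahydro-2H-chromen-4-yl acetate
Conditions: H2 (1 atm), Pd/C, EtOAc, rt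
Reagents that add atoms: none
Why: Heterogeneous hydrogenation of the disubstituted alkene should leave the hindered aldehyde, the acetate and the silyl ether untouched.

Step 10
Reactants: 17 saturated aldehyde
Product: 19 (2S,4R,4aR,8aS)-4-acetoxy-2-heptadecyl-5-oxooctahydro-2H-chromene-8a-carboxylic acid, via desilylated hydroxy aldehyde 18 (not isolated)
Conditions: CrO3, H2SO4, H2O, acetone, 0 °C
Reagents that add atoms: water, O
Why: In this Jones oxidation the aqueous acid cleaves the triethylsilyl ether and chromic acid oxidises the secondary alcohol to the C5 ketone and the formyl group (through its hydrate) to the acid, the acetate surviving; the C5 stereocentre is erased after it has done its relay work.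

Step 11
Reactants: 19 keto acid
Product: 20 (2S,4R)-2-heptadecyl-5-oxo-3,4,5,6,7,8-hexahydro-2H-chromen-4-yl acetate
Conditions: graphite anode, Pt cathode, undivided cell, constant current (about 2.2 F per mol), 2,4,6-collidine, n-Bu4NBF4, MeCN, rt
Reagents that add atoms: none
Why: In this non-Kolbe (Hofer–Moest) anodic decarboxylation the α-alkoxy carboxylate should lose CO2 and a second electron to give the oxocarbenium ion at C8a, which loses the acidic C4a proton next to the C5 ketone to give the conjugated vinylogous ester.

Step 12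
Reactants: 20 acetate of the target
Product: 21 (2S,4R)-2-heptadecyl-4-hydroxy-2,3,4,6,7,8-hexahydro-5H-chromen-5-one
Conditions: K2CO3, MeOH, 0 °C
Reagents that add atoms: none
Why: Mild base-catalysed methanolysis (transesterification) should free the C4 hydroxyl; with C4a now sp2 there is no enolisable position from which the C4 oxygen could be eliminated.

Compound list
1 | furan | c1ccoc1 | starting material
2 | 5-bromopent-1-ene | C=CCCCBr | starting material
3 | 2-furyllithium | [Li]c1ccco1 | intermediate
4 | 2-(pent-4-en-1-yl)furan | C=CCCCc1ccco1 | intermediate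
5 | but-3-en-2-one | CC(=O)C=C | starting material
6 | (3E)-7-(furan-2-yl)hept-3-en-2-one | CC(=O)/C=C/CCCc1ccco1 | intermediate
7 | 1-{(2S,3R)-3-[3-(furan-2-yl)propyl]oxiran-2-yl}ethan-1-one | CC(=O)[C@H]1O[C@@H]1CCCc1ccco1 | intermediate
8 | triethyl[(1-{(2S,3R)-3-[3-(furan-2-yl)propyl]oxiran-2-yl}ethenyl)oxy]silane | C=C(O[Si](CC)(CC)CC)[C@H]1O[C@@H]1CCCc1ccco1 | intermediate
9 | (2R,4aS,5R,8aR)-5-(triethylsilyloxy)-4a,5,6,7,8,8a-hexahydro-2H-2,8a-ethenochromen-4(3H)-one | O=C1C[C@@H]2C=C[C@@]3(CCC[C@@H](O[Si](CC)(CC)CC)[C@H]13)O2 | intermediate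
10 | lithium alkoxide of the 4-alcohol of 9 (oxygen on the bridge face) | [Li+].[O-][C@@H]1C[C@@H]2C=C[C@@]3(CCC[C@@H](O[Si](CC)(CC)CC)[C@H]13)O2 | intermediate
11 | (2R,4R,4aS,5R,8aR)-5-(triethylsilyloxy)-3,4,4a,5,6,7,8,8a-octahydro-2H-2,8a-ethenochromen-4-yl acetate | CC(=O)O[C@@H]1C[C@@H]2C=C[C@@]3(CCC[C@@H](O[Si](CC)(CC)CC)[C@H]13)O2 | intermediate
12 | secondary ozonide (1,2,4-trioxolane) of 11, both bridge orientations | CC(=O)O[C@@H]1C[C@@H]2C3OOC(O3)[C@@]4(CCC[C@@H](O[Si](CC)(CC)CC)[C@H]14)O2 | intermediate
13 | (2R,4R,4aS,5R,8aS)-2,8a-diformyl-5-(triethylsilyloxy)octahydro-2H-chromen-4-yl acetate | O=C[C@H]1C[C@@H](OC(C)=O)[C@H]2[C@H](O[Si](CC)(CC)CC)CCC[C@]2(C=O)O1 | intermediate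
14 | hexadecyltriphenylphosphonium bromide | CCCCCCCCCCCCCCCC[P+](c1ccccc1)(c1ccccc1)c1ccccc1.[Br-] | starting material
15 | hexadecylidenetriphenylphosphorane | CCCCCCCCCCCCCCCC=P(c1ccccc1)(c1ccccc1)c1ccccc1 | intermediate
16 | (2R,4R,4aS,5R,8aS)-8a-formyl-2-[(1Z)-heptadec-1-en-1-yl]-5-(triethylsilyloxy)octahydro-2H-chromen-4-yl acetate | CCCCCCCCCCCCCCC/C=C\[C@H]1C[C@@H](OC(C)=O)[C@H]2[C@H](O[Si](CC)(CC)CC)CCC[C@]2(C=O)O1 | intermediate
17 | (2S,4R,4aS,5R,8aS)-8a-formyl-2-heptadecyl-5-(triethylsilyloxy)octahydro-2H-chromen-4-yl acetate | CCCCCCCCCCCCCCCCC[C@H]1C[C@@H](OC(C)=O)[C@H]2[C@H](O[Si](CC)(CC)CC)CCC[C@]2(C=O)O1 | intermediate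
18 | 5-hydroxy aldehyde from 17 (silyl ether cleaved, other centres as in 17) | CCCCCCCCCCCCCCCCC[C@H]1C[C@@H](OC(C)=O)[C@H]2[C@H](O)CCC[C@]2(C=O)O1 | intermediate
19 | (2S,4R,4aR,8aS)-4-acetoxy-2-heptadecyl-5-oxooctahydro-2H-chromene-8a-carboxylic acid | CCCCCCCCCCCCCCCCC[C@H]1C[C@@H](OC(C)=O)[C@H]2C(=O)CCC[C@]2(C(=O)O)O1 | intermediate
20 | (2S,4R)-2-heptadecyl-5-oxo-3,4,5,6,7,8-hexahydro-2H-chromen-4-yl acetate | CCCCCCCCCCCCCCCCC[C@H]1C[C@@H](OC(C)=O)C2=C(CCCC2=O)O1 | intermediate
21 | (2S,4R)-2-heptadecyl-4-hydroxy-2,3,4,6,7,8-hexahydro-5H-chromen-5-one | CCCCCCCCCCCCCCCCC[C@H]1C[C@@H](O)C2=C(CCCC2=O)O1 | target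

Total step count: 12
Longest linear sequence: 12 steps (from furan)

Steps most likely to fail

Step 5. The cycloaddition may lose facial control if the tether carbon sits syn to the methylene terminus instead of the silyloxy group; once C5 is oxidised this would erode the enantiomeric purity at C2. It may also stop after the first bond, with rearomatisation of the furan, or the activated epoxide may rearrange before the furan attacks. The fallback sets out from 7 and comes back at 9, and generates the free oxyallyl cation by the classical dehydrohalogenation route. Bromide (MgBr2·OEt2, Et2O, −20 °C) should open the epoxide of 7 at the carbon next to the carbonyl with inversion to give (3R,4R)-3-bromo-7-(furan-2-yl)-4-hydroxyheptan-2-one F1. Silylation (Et3SiCl, imidazole, DMF) gives (3R,4R)-3-bromo-7-(furan-2-yl)-4-(triethylsilyloxy)heptan-2-one F2. Under Föhlisch conditions (Et3N, LiClO4, Et2O, or CF3CH2ONa in CF3CH2OH), enolisation toward the methyl group and loss of bromide should give the 2-oxyallyl cation, which undergoes the same intramolecular (4+3) cycloaddition through the chair with the silyloxy group equatorial to give 9.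

Step 8. The ylide may fail to discriminate between the two formyl groups, or may enolise the C2 formyl group and epimerise C2. The fallback sets out from 11 and comes back at 17, replacing the olefination by an sp3–sp3 coupling. Ozonolysis of 11 with NaBH4 work-up gives the diol (2R,4R,4aS,5R,8aS)-2,8a-bis(hydroxymethyl)-5-(triethylsilyloxy)octahydro-2H-chromen-4-yl acetate F3. TsCl in pyridine at −20 °C should sulfonylate only the unhindered hydroxymethyl group on C2, the one on C8a being neopentyl, to give the mono-tosylate F4. Coupling with C16H33MgBr and Li2CuCl4 (catalytic) in THF at −40 °C gives (2S,4R,4aS,5R,8aS)-2-heptadecyl-8a-(hydroxymethyl)-5-(triethylsilyloxy)octahydro-2H-chromen-4-yl acetate F5, and Dess–Martin periodinane oxidises the remaining primary alcohol to 17.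

Step 11. The electrolysis may be overtaken by β-elimination of acetate from the β-acetoxy ketone under the amine base, by radical (Kolbe) dimerisation, or by proton loss toward C8 instead of C4a. The fallback sets out from 17 and comes back at 20, removing the C8a carbon by oxygen insertion instead of decarboxylation and staying on the acidic side throughout. Baeyer–Villiger oxidation of 17 (mCPBA, NaHCO3, CH2Cl2), in which the α-alkoxy quaternary carbon migrates, should give the formate of the 8a-hemiketal F6. PPTS in MeOH removes the silyl ether and exchanges the formate for methoxy to give the 8a-methoxy 5-alcohol F7. Dess–Martin periodinane (NaHCO3) gives the 8a-methoxy 5-ketone F8, and camphorsulfonic acid (catalytic, CH2Cl2) eliminates methanol through the C8a oxocarbenium ion to give 20.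

Further compounds
F1 | step 5 | (3R,4R)-3-bromo-7-(furan-2-yl)-4-hydroxyheptan-2-one | CC(=O)[C@H](Br)[C@H](O)CCCc1ccco1
F2 | step 5 | (3R,4R)-3-bromo-7-(furan-2-yl)-4-(triethylsilyloxy)heptan-2-one | CC(=O)[C@H](Br)[C@H](O[Si](CC)(CC)CC)CCCc1ccco1
F3 | step 8 | (2R,4R,4aS,5R,8aS)-2,8a-bis(hydroxymethyl)-5-(triethylsilyloxy)octahydro-2H-chromen-4-yl acetate | OC[C@H]1C[C@@H](OC(C)=O)[C@H]2[C@H](O[Si](CC)(CC)CC)CCC[C@]2(CO)O1
F4 | step 8 | mono-tosylate of F3 at the hydroxymethyl group on C2 | Cc1ccc(cc1)S(=O)(=O)OC[C@H]1C[C@@H](OC(C)=O)[C@H]2[C@H](O[Si](CC)(CC)CC)CCC[C@]2(CO)O1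
F5 | step 8 | (2S,4R,4aS,5R,8aS)-2-heptadecyl-8a-(hydroxymethyl)-5-(triethylsilyloxy)octahydro-2H-chromen-4-yl acetate | CCCCCCCCCCCCCCCCC[C@H]1C[C@@H](OC(C)=O)[C@H]2[C@H](O[Si](CC)(CC)CC)CCC[C@]2(CO)O1
F6 | step 11 | 8a-formyloxy analogue of 17 (formate of the 8a-hemiketal, other centres as in 17) | CCCCCCCCCCCCCCCCC[C@H]1C[C@@H](OC(C)=O)[C@H]2[C@H](O[Si](CC)(CC)CC)CCC[C@]2(OC=O)O1
F7 | step 11 | 4-acetoxy-2-heptadecyl-8a-methoxyoctahydro-2H-chromen-5-ol (both C8a epimers) | CCCCCCCCCCCCCCCCC[C@H]1C[C@@H](OC(C)=O)[C@H]2[C@H](O)CCCC2(OC)O1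
F8 | step 11 | 4-acetoxy-2-heptadecyl-8a-methoxyoctahydro-2H-chromen-5-one (both C8a epimers) | CCCCCCCCCCCCCCCCC[C@H]1C[C@@H](OC(C)=O)[C@H]2C(=O)CCCC2(OC)O1
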